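## The problem

Target 18 is a linear trimer of 8-methoxy-1-naphthol whose three identical units are joined unsymmetrically: unit A through C2 to C2' of the central unit B, and unit B through C4' to C4'' of unit C. Every unit offers the same two nucleophilic positions, ortho and para to its hydroxyl, so oxidative oligomerisation of the monomer cannot be relied on for this single 2,2':4',4'' connectivity. Each aryl–aryl connection must therefore come from a reaction whose regiochemistry is fixed by the substrates. There are no stereocentres. The C2–C2' axis rotates freely and the C4'–C4'' axis is a 1,1'-binaphthyl axis flanked only by hydrogens, so nothing has to be controlled or relayed. The three peri-hydroxy/methoxy rings are very electron-rich; as free naphthols they are open to aerial oxidation and to electrophiles at their free ortho and para positions. Two hydroxyls are therefore masked through the metal-mediated steps, and the unmasking must avoid oxidants and stray carbon electrophiles. The feature that allows one ring to be built de novo is the hydroxylated ring of unit C. C1'' is oxygenated peri to the C8'' methoxy group, C4'' carries the aryl substituent, and C2'' and C3'' are unsubstituted. This maps onto a 2-methoxybenzoyl unit with exactly one free ortho C–H (future C4a''), a one-carbon carbene equivalent (C2'') and an aryl alkyne (C3'' and C4'').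

## Retrosynthesis

**Endgame, 18 from 17 and 16.** The C3''–H bond of 18 is traced back to a C3''–Si bond in trinaphthol 17, and the two free hydroxyls of units A and B to the methoxymethyl ethers of 16. The acetal is chosen because it also directs the ortho-metalation used earlier and because it falls off in acidic methanol, where the solvent traps the formaldehyde-derived cation. The acetals are removed before the silyl group so that no methoxymethyl cation is ever formed in a strong, non-nucleophilic acid next to three activated rings. The last step then asks only for ipso-protonation at C3''.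

**Key disconnection, 16 from 11 and 15.** The bonds C4''–C4a'' and C2''–C3'' are cut, which removes the whole hydroxylated ring of unit C. This leaves the binaphthyl silyl alkyne 11 and the 2-methoxybenzoyl sulfoxonium ylide 15. The neighbouring cut, the C4'–C4'' biaryl bond, would couple two peri-hindered naphthyl carbons and would need a third regiodefined monomer. The annulation instead draws unit C from a simple benzoyl derivative and sets the peri O/O relationship by construction, since 15 has only one ortho C–H. The hindered aryl–naphthyl junction is made by alkyne insertion rather than by joining two hindered sp2 centres. The forward reaction must insert the alkyne with the aryl-bearing carbon next to the arene; the trimethylsilyl group is placed on the alkyne for that purpose. It must also tolerate two acetals and the C–Si bond.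

**Ylide 15 from 12 and 13.** The bond between the carbonyl carbon and the ylide carbon is cut, giving acid chloride 12 and sulfoxonium salt 13; the salt is converted in the flask to methylide 14. This is a one-step acylation with no selectivity question.

**Alkyne 11 from 9 and 10.** The C4'–C(sp) bond is cut, giving bromide 9 and silylacetylene 10. An sp–sp2 coupling is little affected by the peri hydrogen at C5', and it introduces both alkyne carbons and the silyl group in one operation.

**Binaphthyl 9 from 5 and 8.** The C2–C2' bond is cut, giving boronate 5 (unit A) and the 2-iodo-4-bromo naphthalene 8 (unit B). The iodide/bromide pair lets the biaryl bond form at C2' while the C4' bromide waits for the alkyne. The alternative, a symmetric 2,2'-binaphthyl brominated once afterwards, would depend on statistical differentiation of two identical rings; it is kept as a fallback.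

**Monomers 5 and 8 from 2, and 2 from 1.** Boronate 5 comes from acetal 3 by ortho-lithiation to aryllithium 4 and borylation, and 3 comes from naphthol 2. Dihalide 8 comes from 2 by para-bromination to 6, ortho-iodination to 7 and acetal formation. Both halogenations are done on the free naphthol, where the hydroxyl dominates over the methoxy group and directs substitution into its own ring. Naphthol 2 is the monomethyl ether of diol 1. Units A and B thus come from one monomer and unit C from acid chloride 12.

## Roads not taken

**Alternative 1:** The central ring of unit B is cut at C3'–C4' and C1'–C2'. In the forward sense the lithiated toluate A2, a diarylmethane carrying unit C, adds to the CH2 terminus of the α-aryl vinyl sulfone A3, which carries unit A. The resulting sulfonyl carbanion acylates the ester, and loss of sulfinate with enolisation gives A1, the target with units A and C as benzyl ethers. The merits are real. The two outer units arrive on separate fragments, the regiochemistry is fixed by connectivity with no insertion sense to control and no spectator group to remove, and A1 is one hydrogenolysis from 18. The weak points are the following: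
- The nucleophile is a doubly benzylic, delocalised and hindered anion.
- The intermediate carbanion is tertiary, bears a bulky ortho-substituted naphthyl group, and must attack an ester flanked by an ortho methoxy group.
- A2 and A3 each need their own multi-step synthesis, and the C4'–C4'' connection has to be made first as a diarylmethane.

In regiochemical certainty and in its endgame this road is better than the chosen one. The chosen plan sets against it that both coupling partners 11 and 15 come from one monomer and a commercial acid chloride, and that its ring-forming step belongs to an established catalytic reaction class.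

**Alternative 2:** The hydroxylated ring of unit A is cut at C1–C2. A strong lithium amide base deprotonates the benzylic allylic CH2 of the o-(3-arylallyl)benzamide A5. The aryl-bearing terminus of the 1,3-diarylallyl anion attacks the diethylamide carbonyl, and loss of the amide leaving group with enolisation gives A4, the target with units B and C as benzyl ethers. The amide is an excellent ortho-director, so the allyl side chain is easy to install; the cyclisation needs no metal catalyst and leaves no spectator group. The weak points are the following:
- The ring being built belongs to a terminal unit, so the complete B–C binaphthyl, with a three-carbon handle at C2', must be made first, and its hindered C4'–C4'' bond must be formed by a cross-coupling anyway.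
- The allyl anion is highly stabilised and has to react through its more hindered terminus, in a cisoid geometry, with a twisted 2,6-disubstituted tertiary amide.

This road is equal to the chosen plan in regiochemical clarity and better in having no desilylation. It is clearly longer, and its key step asks more of a poor electrophile than the rhodium annulation asks of 11.

**Alternative 3:** The same ring as in the chosen plan is cut, but at C3''=C4''. The second-generation Hoveyda–Grubbs catalyst closes the allyl ketone onto the 1,1-diarylethene of diene A7 with extrusion of the two terminal CH2 groups. The naphthalen-1(2H)-one formed enolises to A6, the target with units A and B as benzyl ethers. The attraction is that C3'' arrives as CH, so there is no silyl group, no insertion regiochemistry and a neutral key step. The weak points are the following: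
- A 1,1-diarylethene with two ortho-substituted aryl groups is among the least willing metathesis partners, and the ring closure must form a trisubstituted styrenic alkene at that carbon.
- The allyl aryl ketone can isomerise to the conjugated enone under base or ruthenium hydride, after which ring closure is impossible.
- A7 itself requires a hindered diarylethene and an allyl ketone on a 2,6-disubstituted benzene.

This road is better in directness from key step to target and in freedom from the regiochemical question. The chosen plan sets against it a two-component assembly from much simpler partners, and a ring closure that does not depend on metathesis at a hindered diaryl alkene.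

Key step: step 10

Assumption: the two biaryl axes of 18 are treated as stereochemically undefined, as in the target SMILES, because neither should be configurationally stable at room temperature.

## Route

Step 1
Reactants: 1 naphthalene-1,8-diol
Product: 2 8-methoxynaphthalen-1-ol
Conditions: MeI (1.1 equiv), K2CO3, acetone, reflux
Reagents that add atoms: iodomethane, CI
Why: Williamson ether synthesis; the first naphthoxide is stabilised by the peri hydrogen bond and the remaining O–H is much less acidic, so carbonate should stop at the monoether.

Step 2
Reactants: 2 8-methoxynaphthalen-1-ol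
Product: 3 1-methoxy-8-(methoxymethoxy)naphthalene
Conditions: NaH, MOMCl, DMF, 0 °C to rt
Reagents that add atoms: chloromethyl methyl ether, COCCl
Why: O-alkylation of the sodium naphthoxide to the methoxymethyl acetal; the small electrophile should tolerate the peri methoxy neighbour.

Step 3
Reactants: 3 1-methoxy-8-(methoxymethoxy)naphthalene
Product: 5 2-[8-methoxy-1-(methoxymethoxy)naphthalen-2-yl]-4,4,5,5-tetramethyl-1,3,2-dioxaborolane, via aryllithium 4 (not isolated)
Conditions: n-BuLi, TMEDA, Et2O, 0 °C to rt; then i-PrOBpin, −78 °C to rt; aq. NH4Cl
Reagents that add atoms: 2-isopropoxy-4,4,5,5-tetramethyl-1,3,2-dioxaborolane, CC(C)OB1OC(C)(C)C(C)(C)O1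
Why: Directed ortho-metalation; the chelating OCH2OMe group is a stronger director than the methoxy group, so lithium should go to C2 rather than C7, and the borate ester traps the aryllithium as the pinacol boronate.

Step 4
Reactants: 2 8-methoxynaphthalen-1-ol
Product: 6 4-bromo-8-methoxynaphthalen-1-ol
Conditions: NBS (1.0 equiv), MeCN, −20 to 0 °C, dark
Reagents that add atoms: N-bromosuccinimide, O=C1CCC(=O)N1Br
Why: Electrophilic aromatic bromination; the hydroxyl activates its own ring more strongly than the methoxy group activates the other, and in acetonitrile the unhindered para position C4 should be attacked.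

Step 5
Reactants: 6 4-bromo-8-methoxynaphthalen-1-ol
Product: 7 4-bromo-2-iodo-8-methoxynaphthalen-1-ol
Conditions: NIS, TsOH·H2O (cat.), MeCN, 0 °C to rt, dark
Reagents that add atoms: N-iodosuccinimide, O=C1CCC(=O)N1I
Why: Electrophilic aromatic iodination; with C4 blocked, C2 is the only remaining position activated by the hydroxyl.

Step 6
Reactants: 7 4-bromo-2-iodo-8-methoxynaphthalen-1-ol
Product: 8 4-bromo-2-iodo-8-methoxy-1-(methoxymethoxy)naphthalene
Conditions: NaH, MOMCl, DMF, 0 °C to rt
Reagents that add atoms: chloromethyl methyl ether, COCCl
Why: Acetal protection as in step 2; the free hydroxyl would otherwise interfere with the couplings and with the rhodium carbene of the key step.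

Step 7
Reactants: 5 2-[8-methoxy-1-(methoxymethoxy)naphthalen-2-yl]-4,4,5,5-tetramethyl-1,3,2-dioxaborolane; 8 4-bromo-2-iodo-8-methoxy-1-(methoxymethoxy)naphthalene
Product: 9 4-bromo-8,8'-dimethoxy-1,1'-bis(methoxymethoxy)-2,2'-binaphthalene
Conditions: Pd(PPh3)4 (cat.), K2CO3, DME/H2O, 70 °C
Reagents that add atoms: none
Why: Suzuki–Miyaura coupling; oxidative addition of zerovalent palladium to the C–I bond is much faster than to the C–Br bond, so the biaryl bond should form at C2' and the C4' bromide remain.

Step 8
Reactants: 9 4-bromo-8,8'-dimethoxy-1,1'-bis(methoxymethoxy)-2,2'-binaphthalene; 10 ethynyltrimethylsilane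
Product: 11 {[8,8'-dimethoxy-1,1'-bis(methoxymethoxy)-[2,2'-binaphthalen]-4-yl]ethynyl}trimethylsilane
Conditions: PdCl2(PhCN)2 (cat.), P(t-Bu)3 (cat.), CuI (cat.), i-Pr2NH, 1,4-dioxane, rt to 50 °C
Reagents that add atoms: none
Why: Sonogashira coupling; the electron-rich bulky phosphine should allow oxidative addition to the electron-rich, peri-flanked bromide near room temperature, where the alkynyl C–Si bond is not touched by the amine.

Step 9
Reactants: 12 2-methoxybenzoyl chloride; 13 trimethylsulfoxonium iodide
Product: 15 2-[dimethyl(oxo)-λ6-sulfanylidene]-1-(2-methoxyphenyl)ethan-1-one, via dimethylsulfoxonium methylide 14 (not isolated)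
Conditions: 13 (3 equiv), KOt-Bu (3 equiv), THF, reflux; then 12, 0 °C to rt
Reagents that add atoms: none
Why: Acylation of the Corey–Chaykovsky sulfoxonium methylide; a second equivalent of 14 deprotonates the acylsulfoxonium salt to give the stabilised keto ylide.

Step 10
Reactants: 11 {[8,8'-dimethoxy-1,1'-bis(methoxymethoxy)-[2,2'-binaphthalen]-4-yl]ethynyl}trimethylsilane; 15 2-[dimethyl(oxo)-λ6-sulfanylidene]-1-(2-methoxyphenyl)ethan-1-one
Product: 16 4-[8,8'-dimethoxy-1,1'-bis(methoxymethoxy)-[2,2'-binaphthalen]-4-yl]-8-methoxy-3-(trimethylsilyl)naphthalen-1-ol
Conditions: [Cp*RhCl2]2 (cat.), AgSbF6 (cat.), NaOAc (cat.), 15 (1.5–2 equiv), DCE, 80 °C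
Reagents that add atoms: none
Why: Chloride abstraction by AgSbF6 gives a cationic Cp* complex of trivalent rhodium; ylide 15 binds it and directs acetate-assisted metalation of its only free ortho C–H (future C4a''), so the methoxy group must end peri to the new hydroxyl. Alkyne 11 then inserts into the aryl–rhodium bond with its naphthyl-bearing carbon bonding to the arene (C4''–C4a'') and its silyl-bearing carbon on rhodium. The ylide carbon, held on rhodium in a seven-membered metallacycle, loses dimethyl sulfoxide to give a rhodium carbene, and 1,1-migratory insertion of the alkenyl group forms C2''–C3''. Protodemetalation and enolisation of the resulting naphthalen-1(2H)-one give naphthol 16 and return the catalyst, so the step is redox-neutral. The closest known reaction type is the annulation of benzoyl sulfoxonium ylides with internal alkynes to 1-naphthols under this catalyst system. The one ring closed is the six-membered hydroxylated ring of unit C, by a formal (4+2) annulation in which C8a'', C4a'', C1'' and C2'' come from 15 and C3'' and C4'' from 11; no stereocentre is formed. The selectivity needed is the sense of alkyne insertion: the trimethylsilyl group should take the rhodium-bound carbon, as silyl alkynes do in Larock-type annulations, because silicon stabilises the adjacent carbon–metal bond and the electron-rich 4-alkoxynaphthyl group polarises the alkyne in the same direction. NaOAc buffers the acid released on metalation so that the acetals and the C–Si bonds survive, and 15 is used in excess because the ylide slowly decomposes.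

Step 11
Reactants: 16 4-[8,8'-dimethoxy-1,1'-bis(methoxymethoxy)-[2,2'-binaphthalen]-4-yl]-8-methoxy-3-(trimethylsilyl)naphthalen-1-ol
Product: 17 4-[4-hydroxy-5-methoxy-2-(trimethylsilyl)naphthalen-1-yl]-8,8'-dimethoxy-[2,2'-binaphthalene]-1,1'-diol
Conditions: HCl (3 M aq.), MeOH/THF, 40–50 °C, argon
Reagents that add atoms: none
Why: Acid-catalysed acetal cleavage; methanol intercepts the methoxymethyl cation as dimethoxymethane so the electron-rich rings are not alkylated, and the aryl–silicon bond at the unactivated C3'' should largely survive dilute acid (any desilylated material converges in step 12).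

Step 12
Reactants: 17 4-[4-hydroxy-5-methoxy-2-(trimethylsilyl)naphthalen-1-yl]-8,8'-dimethoxy-[2,2'-binaphthalene]-1,1'-diol
Product: 18 4-(4-hydroxy-5-methoxynaphthalen-1-yl)-8,8'-dimethoxy-[2,2'-binaphthalene]-1,1'-diol
Conditions: TFA, CH2Cl2, 0 °C to rt, argon
Reagents that add atoms: none
Why: Acid ipso-protodesilylation; protonation at C3'' gives an arenium ion stabilised by the β-silicon effect and favoured by relief of strain between the silyl group and the C4'' aryl group, while protonation elsewhere is reversible, and the silyl ester by-product is volatile.

## Compound list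

1 | naphthalene-1,8-diol | Oc1cccc2cccc(O)c12 | starting material
2 | 8-methoxynaphthalen-1-ol | COc1cccc2cccc(O)c12 | intermediate
3 | 1-methoxy-8-(methoxymethoxy)naphthalene | COCOc1cccc2cccc(OC)c12 | intermediate
4 | [8-methoxy-1-(methoxymethoxy)naphthalen-2-yl]lithium | [Li]c1ccc2cccc(OC)c2c1OCOC | intermediate
5 | 2-[8-methoxy-1-(methoxymethoxy)naphthalen-2-yl]-4,4,5,5-tetramethyl-1,3,2-dioxaborolane | COCOc1c(B2OC(C)(C)C(C)(C)O2)ccc2cccc(OC)c12 | intermediate
6 | 4-bromo-8-methoxynaphthalen-1-ol | COc1cccc2c(Br)ccc(O)c12 | intermediate
7 | 4-bromo-2-iodo-8-methoxynaphthalen-1-ol | COc1cccc2c(Br)cc(I)c(O)c12 | intermediate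
8 | 4-bromo-2-iodo-8-methoxy-1-(methoxymethoxy)naphthalene | COCOc1c(I)cc(Br)c2cccc(OC)c12 | intermediate
9 | 4-bromo-8,8'-dimethoxy-1,1'-bis(methoxymethoxy)-2,2'-binaphthalene | COCOc1c(-c2cc(Br)c3cccc(OC)c3c2OCOC)ccc2cccc(OC)c12 | intermediate
10 | ethynyltrimethylsilane | C#C[Si](C)(C)C | starting material
11 | {[8,8'-dimethoxy-1,1'-bis(methoxymethoxy)-[2,2'-binaphthalen]-4-yl]ethynyl}trimethylsilane | COCOc1c(-c2cc(C#C[Si](C)(C)C)c3cccc(OC)c3c2OCOC)ccc2cccc(OC)c12 | intermediate
12 | 2-methoxybenzoyl chloride | COc1ccccc1C(Cl)=O | starting material
13 | trimethylsulfoxonium iodide | C[S+](C)(C)=O.[I-] | starting material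
14 | dimethylsulfoxonium methylide | C=S(C)(C)=O | intermediate
15 | 2-[dimethyl(oxo)-λ6-sulfanylidene]-1-(2-methoxyphenyl)ethan-1-one | COc1ccccc1C(=O)C=S(C)(C)=O | intermediate
16 | 4-[8,8'-dimethoxy-1,1'-bis(methoxymethoxy)-[2,2'-binaphthalen]-4-yl]-8-methoxy-3-(trimethylsilyl)naphthalen-1-ol | COc1cccc2c(-c3cc(-c4ccc5cccc(OC)c5c4OCOC)c(OCOC)c4c(OC)cccc34)c([Si](C)(C)C)cc(O)c12 | intermediate
17 | 4-[4-hydroxy-5-methoxy-2-(trimethylsilyl)naphthalen-1-yl]-8,8'-dimethoxy-[2,2'-binaphthalene]-1,1'-diol | COc1cccc2c(-c3cc(-c4ccc5cccc(OC)c5c4O)c(O)c4c(OC)cccc34)c([Si](C)(C)C)cc(O)c12 | intermediate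
18 | 4-(4-hydroxy-5-methoxynaphthalen-1-yl)-8,8'-dimethoxy-[2,2'-binaphthalene]-1,1'-diol | COc1cccc2ccc(-c3cc(-c4ccc(O)c5c(OC)cccc45)c4cccc(OC)c4c3O)c(O)c12 | target

## Step count and risks

Total step count: 12. Longest linear sequence: 9 steps (steps 1, 4, 5, 6, 7, 8, 10, 11, 12).

**Step 10 (key step).** Three things could go wrong.
- The alkyne could insert in the opposite sense. In aryl/alkyl alkynes the aryl-bearing carbon normally takes the rhodium-bound position, and here that preference competes with the silyl group.
- The alkynyl C–Si bond could be cleaved by silver or acid before insertion, leaving a terminal alkyne that inserts unselectively or oligomerises.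
- Insertion of the hindered alkyne could be slow enough that the ylide decomposes first.

The fallback abandons the annulation and makes the C4'–C4'' bond directly.
- Bromide 9 is converted by Miyaura borylation (B2pin2, PdCl2(dppf), KOAc) into 2-[8,8'-dimethoxy-1,1'-bis(methoxymethoxy)-[2,2'-binaphthalen]-4-yl]-4,4,5,5-tetramethyl-1,3,2-dioxaborolane F1.
- Bromonaphthol 6 is protected (NaH, MOMCl) as 1-bromo-5-methoxy-4-(methoxymethoxy)naphthalene F2.
- Suzuki–Miyaura coupling of F1 with F2 (Pd(OAc)2, SPhos, K3PO4) gives 4-[5-methoxy-4-(methoxymethoxy)naphthalen-1-yl]-8,8'-dimethoxy-1,1'-bis(methoxymethoxy)-2,2'-binaphthalene F3.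
- Acidic methanol as in step 11 removes the three acetals of F3 and the route is rejoined at 18.

**Step 12.** Ipso-protonation at C3'' is not assisted by the hydroxyl, which is meta to it. Desilylation may therefore be slow, and meanwhile the free trinaphthol is exposed to strong acid and may oxidise or condense. The fallback sets out from 16 and removes silicon under basic conditions before the acetals. KOSiMe3 in wet DMSO (base-catalysed protodesilylation through a pentacoordinate silicate) should give 4-[8,8'-dimethoxy-1,1'-bis(methoxymethoxy)-[2,2'-binaphthalen]-4-yl]-8-methoxynaphthalen-1-ol F4. Acidic methanol then removes the acetals of F4 and gives 18 directly.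

**Step 3.** Lithiation may occur in part at C7, ortho to the methoxy group, or at the acetal CH2, which would give isomeric boronates that are hard to separate. The fallback sets out from 2 and places the handle by halogenation.
- Amine-mediated ortho-bromination (NBS, cat. i-Pr2NH, CH2Cl2) gives 2-bromo-8-methoxynaphthalen-1-ol F5.
- Protection (NaH, MOMCl) gives 2-bromo-8-methoxy-1-(methoxymethoxy)naphthalene F6.
- Miyaura borylation of F6 (B2pin2, PdCl2(dppf), KOAc) returns to the route at 5.

**Step 7.** Coupling may continue at the C4' bromide once the iodide is consumed, and the ortho-alkoxy boronate may protodeboronate before it transmetalates to the hindered palladium centre. The fallback removes the second halogen from the coupling and sets out from aryllithium 4.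
- Quenching 4 with I2 gives 2-iodo-8-methoxy-1-(methoxymethoxy)naphthalene F7.
- Suzuki–Miyaura coupling of F7 with 5 gives the symmetric 8,8'-dimethoxy-1,1'-bis(methoxymethoxy)-2,2'-binaphthalene F8.
- Acidic methanol gives 8,8'-dimethoxy-[2,2'-binaphthalene]-1,1'-diol F9.
- One equivalent of NBS in MeCN brominates para to one hydroxyl and gives 4-bromo-8,8'-dimethoxy-[2,2'-binaphthalene]-1,1'-diol F10. Selectivity between the two identical rings rests on stoichiometry alone.
- Double protection of F10 (NaH, MOMCl) returns to the route at 9.

## Further compounds

F1 | step 10 | 2-[8,8'-dimethoxy-1,1'-bis(methoxymethoxy)-[2,2'-binaphthalen]-4-yl]-4,4,5,5-tetramethyl-1,3,2-dioxaborolane | COCOc1c(-c2cc(B3OC(C)(C)C(C)(C)O3)c3cccc(OC)c3c2OCOC)ccc2cccc(OC)c12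
F2 | step 10 | 1-bromo-5-methoxy-4-(methoxymethoxy)naphthalene | COCOc1ccc(Br)c2cccc(OC)c12
F3 | step 10 | 4-[5-methoxy-4-(methoxymethoxy)naphthalen-1-yl]-8,8'-dimethoxy-1,1'-bis(methoxymethoxy)-2,2'-binaphthalene | COCOc1c(-c2cc(-c3ccc(OCOC)c4c(OC)cccc34)c3cccc(OC)c3c2OCOC)ccc2cccc(OC)c12
F4 | step 12 | 4-[8,8'-dimethoxy-1,1'-bis(methoxymethoxy)-[2,2'-binaphthalen]-4-yl]-8-methoxynaphthalen-1-ol | COc1cccc2c(-c3cc(-c4ccc5cccc(OC)c5c4OCOC)c(OCOC)c4c(OC)cccc34)ccc(O)c12
F5 | step 3 | 2-bromo-8-methoxynaphthalen-1-ol | COc1cccc2ccc(Br)c(O)c12
F6 | step 3 | 2-bromo-8-methoxy-1-(methoxymethoxy)naphthalene | COCOc1c(Br)ccc2cccc(OC)c12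
F7 | step 7 | 2-iodo-8-methoxy-1-(methoxymethoxy)naphthalene | COCOc1c(I)ccc2cccc(OC)c12
F8 | step 7 | 8,8'-dimethoxy-1,1'-bis(methoxymethoxy)-2,2'-binaphthalene | COCOc1c(-c2ccc3cccc(OC)c3c2OCOC)ccc2cccc(OC)c12
F9 | step 7 | 8,8'-dimethoxy-[2,2'-binaphthalene]-1,1'-diol | COc1cccc2ccc(-c3ccc4cccc(OC)c4c3O)c(O)c12
F10 | step 7 | 4-bromo-8,8'-dimethoxy-[2,2'-binaphthalene]-1,1'-diol | COc1cccc2ccc(-c3cc(Br)c4cccc(OC)c4c3O)c(O)c12
A1 | alternative 1 | 2-[1-(benzyloxy)-8-methoxynaphthalen-2-yl]-4-[4-(benzyloxy)-5-methoxynaphthalen-1-yl]-8-methoxynaphthalen-1-ol | COc1cccc2ccc(-c3cc(-c4ccc(OCc5ccccc5)c5c(OC)cccc45)c4cccc(OC)c4c3O)c(OCc3ccccc3)c12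
A2 | alternative 1 | methyl 2-{[4-(benzyloxy)-5-methoxynaphthalen-1-yl]methyl}-6-methoxybenzoate | COC(=O)c1c(OC)cccc1Cc1ccc(OCc2ccccc2)c2c(OC)cccc12
A3 | alternative 1 | 1-(benzyloxy)-8-methoxy-2-[1-(phenylsulfonyl)ethenyl]naphthalene | C=C(c1ccc2cccc(OC)c2c1OCc1ccccc1)S(=O)(=O)c1ccccc1
A4 | alternative 2 | 1'-(benzyloxy)-4'-[4-(benzyloxy)-5-methoxynaphthalen-1-yl]-8,8'-dimethoxy-[2,2'-binaphthalen]-1-ol | COc1cccc2ccc(-c3cc(-c4ccc(OCc5ccccc5)c5c(OC)cccc45)c4cccc(OC)c4c3OCc3ccccc3)c(O)c12
A5 | alternative 2 | 2-[(E)-3-{1-(benzyloxy)-4-[4-(benzyloxy)-5-methoxynaphthalen-1-yl]-8-methoxynaphthalen-2-yl}prop-2-en-1-yl]-N,N-diethyl-6-methoxybenzamide | CCN(CC)C(=O)c1c(OC)cccc1C/C=C/c1cc(-c2ccc(OCc3ccccc3)c3c(OC)cccc23)c2cccc(OC)c2c1OCc1ccccc1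
A6 | alternative 3 | 4-[1,1'-bis(benzyloxy)-8,8'-dimethoxy-[2,2'-binaphthalen]-4-yl]-8-methoxynaphthalen-1-ol | COc1cccc2c(-c3cc(-c4ccc5cccc(OC)c5c4OCc4ccccc4)c(OCc4ccccc4)c4c(OC)cccc34)ccc(O)c12
A7 | alternative 3 | 1-(2-{1-[1,1'-bis(benzyloxy)-8,8'-dimethoxy-[2,2'-binaphthalen]-4-yl]ethenyl}-6-methoxyphenyl)but-3-en-1-one | C=CCC(=O)c1c(OC)cccc1C(=C)c1cc(-c2ccc3cccc(OC)c3c2OCc2ccccc2)c(OCc2ccccc2)c2c(OC)cccc12
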